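Each of the new flasks holds 5.0 mM of starting material against 1.05 equiv of reagent, with 1.50 mM of capture agent, and is read at 2.5 min. Sunday's starts with everything together. Tuesday's feeds the starting material and Saturday's the reagent.

| flask | starting material | reagent | capture agent | remark | time |
|---|---|---|---|---|---|
| epsilon | 5 mM | 1.05 equiv | 1.5 mM | run made earlier |  |
| eta | 5 mM | 1.05 equiv | 2.2 mM | run made earlier |  |
| Sunday's | 5.0 mM | 1.05 equiv | 1.50 mM | everything together at the start | 2.5 min |
| Tuesday's | 5.0 mM (fed, over 1.0 min) | 1.05 equiv | 1.50 mM | all else is in the flask from the start; the feed brings no volume worth counting | 2.5 min |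
| Saturday's | 5.0 mM | 1.05 equiv (fed, over 1.0 min) | 1.50 mM | all else is in the flask from the start; the feed brings no volume worth counting | 2.5 min |

| run | time / s | product / % | starting material / % |
|---|---|---|---|
| epsilon | 25.0 | 9 | 78 |
| epsilon | 50.0 | 19 | 64 |
| epsilon | 60.0 | 24 | 59 |
| epsilon | 90.0 | 36 | 46 |
| eta | 12.0 | 4 | 89 |
| eta | 25.0 | 9 | 78 |
| eta | 30.0 | 9 | 74 |
| eta | 50.0 | 18 | 62 |

(scatter of a reading: 1.5 percentage points)



1. which flask leads in amount of product, in percent of the starting material charged ("all alike" within 1.5 percentage points) (Sunday's / Tuesday's / Saturday's / all alike)
2. how much product is there at the end, in percent of the starting material charged: Sunday's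
3. how much product is there at the end, in percent of the starting material charged: Tuesday's
4. how much product is there at the end, in percent of the starting material charged: Saturday's

Two numbers seem at odds: the feed lasts 1.0 min, yet the delay reckoned here is 30.0 s. A steady feed delivers its charge, on average, at half the feed time. Each fed flask is therefore reckoned as Sunday's started that much later. The reckoning here takes the loss of starting material as a meeting with reagent, and on that assumption it uses the same delay for either feed.

At 50.0 s, the eta run, with 2.2 mM of capture agent, reads 62% of starting material, against 64% in the epsilon run with 1.5 mM. That difference is near the scatter of 1.5 percentage points, so the two runs are pooled. Partners charged about equally follow: fraction left = 1/(1 + t/τ). Here τ is the meeting time, the second-order half-life. The 4 readings from 50.0 s on give a mean of 83.4 s.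

So Sunday's is reckoned to keep 35.7% of its starting material, and each fed flask 41.0%. In the epsilon run at 90.0 s, 18.0% of the charge is neither starting material nor product. Holding that gap gives 46.3% product for Sunday's and 41.0% for each fed flask.

The forecast names Sunday's, with 52% (44% to 59%) there and 46% and 46% (each 38% to 54%) for the feeds: “The two feeds are nearly symmetric”. The reckoning here sits lower than its central figure for Sunday's.

Sunday's ends with 51.0% product, Tuesday's with 43.9% and Saturday's with 43.9%, so Sunday's leads. Sunday's still holds 36.3% of its starting material at 2.50 min.

    open intermediate + capture agent → trapped intermediate (k = 2.79 L mol⁻¹ s⁻¹)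
    starting material + reagent → open intermediate + released group (k = 2.14 L mol⁻¹ s⁻¹)
    crystals ⇌ released group, rate k3*(cs3 - [released group]) while solid is left; crystals form when [released group] > cs3 (solubility = 0.0520 mM, k = 7.95 s⁻¹)
    open intermediate → product (k = 0.0307 s⁻¹)

A neighbour of Sunday's takes 8.5 mM of starting material, with equivalents and time held. Scaled inversely with the charge, its meeting time comes to 49.0 s, and that is reckoned to leave 24.6% of the starting material. That neighbour holds 24.6% of starting material and 62.6% of product at 2.50 min.

Readings and results stem from a simulated flask on assumed constants; the scatter is artificial.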